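## Analysis of the target

Glomelliferic acid 16 is a depside: two separate benzene rings joined by a single aryl ester, with no ring fusion and no stereocentre. Ring A is a 2-hydroxy-4-methoxybenzoyl unit whose C6 carries a 2-oxopentyl chain. Ring B is 2,4-dihydroxy-6-pentylbenzoic acid (11), acylated on its C4 oxygen. Because 16 is achiral, the one stereocentre that appears in the intermediates (the carbinol carbon of the chain) can be carried as a racemate and is erased by oxidation.

The sensitive groups are the aryl ester, which bases and nucleophiles cleave, and the salicylic acid of ring B, which decarboxylates on heating or in acid. The chain oxygen is also sensitive: it lies δ to the ring A carboxyl carbon, so a free carbinol there, or the enol of the ketone, can close a six-membered lactone and expel ring B.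

Three things make the synthesis hard. The ring A acid has two ortho substituents and must acylate one of the two phenols of ring B. The chain sits at C6, meta to both ring A oxygens, where electrophilic substitution will not place it. Its oxygen must be masked while the ester is made and then revealed without leaving a free alcohol beside the aryl ester.

The strategy rests on one feature of ring A. The C1 carboxyl has exactly one open ortho position, C6, and the chain at C6 carries its oxygen on the second carbon. That is the pattern produced when a metal at C6 opens a terminal epoxide at its CH2 group, so acid 3 and epoxide 4 map onto ring A directly.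

## Retrosynthetic reasoning

**From 16 to 15.** The last bonds set free are the two O–CH2Ph bonds: the benzyl ether on the C2 oxygen of ring A and the benzyl ester of ring B. Hydrogenolysis is neither acidic nor basic, and 16 tolerates neither (depside cleavage, decarboxylation of ring B). Both groups fall in one operation, so dibenzyl compound 15 is the penultimate intermediate.

**From 15 to 13.** No skeletal bond is cut; the ketone of 15 is traced back to the silyl-protected carbinol 13. The carbinol level is what the key step delivers. It cannot be raised to the ketone before the ester is made, because a ketone δ to an activated carboxyl closes to an isocoumarin. The free carbinol 14 cannot be kept beside the aryl ester either, since it would close to lactone 6 and expel 12. The forward reaction must therefore take the silyl ether to the ketone in one operation in which 14 is only a passing species. A Jones oxidation does this: its aqueous acid uncovers the carbinol more slowly than the oxidant consumes it.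

**From 13 to 9 and 12.** The ester C(=O)–O bond between the rings is the only bond joining the two halves. Cutting it gives two pieces of similar size, ring A acid 9 and ring B phenol 12. The forward reaction must acylate the C4 hydroxyl of 12 and leave the C2 hydroxyl, which is hydrogen-bonded to the neighbouring ester carbonyl. It must also activate the doubly ortho-substituted carboxyl of 9 without ionizing it to an acylium ion, which the δ-silyloxy oxygen would trap. A carbodiimide with an acyl-transfer catalyst meets both demands.

**From 12 to 10.** Ring B needs only its benzyl ester O–CH2 bond and its C1–carboxyl bond. Compound 12 goes back to acid 11, and 11 to olivetol 10 by ortho carboxylation. The cut is made there because 10 is bought with the pentyl group and both oxygens in place.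

**From 9 to 6.** Acid 9 is the opened and protected form of lactone 6. The lactone C(=O)–O bond is cleaved by base to the carboxylate salt 7, both oxygens are silylated (8), and the silyl ester alone is hydrolysed. The detour through the salt is needed because the free hydroxy acid 5 closes back to 6 as soon as it forms. The carbinol may never be free while the carboxyl is protonated or activated.

**From 6 to 3 and 4 (key disconnection).** Two bonds are cut in lactone 6: the bond from C6 of ring A to the chain CH2, and the lactone O–C(=O) bond. This leaves benzoic acid 3 and epoxide 4, by way of hydroxy acid 5. C6 is the right place to cut because it is out of reach of electrophilic substitution and the only handle next to it is the carboxyl group. Epoxide 4 brings all five chain carbons and puts its oxygen on the second one, where the ketone of 16 belongs. The gain is the whole ring A side chain in one catalytic step, with carbinol and carboxyl tied together in a lactone that can be isolated. The forward reaction must palladate 3 at C6 only, open 4 at its terminal carbon only, and close the lactone.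

**From 3 to 1.** Acid 3 comes from 1 by benzylation of both acidic oxygens (2) and saponification of the ester. Compound 1 is bought with the ring A oxygen pattern complete, methyl ether included. Benzyl is chosen for the phenol because it leaves together with the ring B ester in the last step and occupies C2, so that C6 is the only C–H next to the carboxyl.

## Alternatives that were turned down

**Alternative 1:** Ring B is cut at its C6–pentyl and C1–carboxyl bonds.
- **Forward step.** Fluoroarene A1 (1-fluoro-3,5-dimethoxybenzene) is lithiated between fluorine and a methoxyl group and eliminates fluoride to give aryne A2 (3,5-dimethoxybenzyne). A pentyl Grignard reagent adds to the aryne carbon remote from the neighbouring methoxyl, and the aryl metal so formed is carboxylated to A3 (2,4-dimethoxy-6-pentylbenzoic acid).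
- **For it.** Two C–C bonds form in one flask. The relation of pentyl to carboxyl is fixed by the mechanism, which is a firmer regiochemical guarantee than the carboxylation of 10 in step 6. On this point the alternative is stronger.
- **Against it.** A3 carries both oxygens as methyl ethers, whereas the depside needs the C4 oxygen free. Removing two aryl methyl ethers from an electron-rich salicylic-type acid needs a strong Lewis acid, under which such acids decarboxylate. The benzyl ester must still be made, so 12 is reached in more steps than from 10.
- **Comparison.** The aryne step solves ring B, the half that is close to a purchasable compound, and leaves the oxygenated chain at C6 of ring A untouched. The chosen strategy spends its key step on that chain and accepts a less certain but two-step ring B.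

**Alternative 2:** Ring B is made non-aromatic by cutting C1–C6 and C2–C3.
- **Forward step.** Malonate A5 (dibenzyl malonate) adds in a Michael reaction to enone A4 ((E)-non-3-en-2-one) under a benzyloxide base. The methyl ketone enolate then closes onto one ester group in a Claisen condensation to give cyclohexenone A6 (benzyl 2-hydroxy-4-oxo-6-pentylcyclohex-2-ene-1-carboxylate, racemic). Dehydrogenation, before or after the depside bond is made, turns it into the resorcinol ring.
- **For it.** The materials are cheap and acyclic, the benzyl ester is present from the start, and all substituents are placed by construction. Aromatization of A6 would give 12 in two steps with no regiochemical question and without passing through the decarboxylation-prone acid 11. As a supply of ring B it is at least as strong as steps 6 and 7 and could replace them without touching the rest.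
- **Against it.** Aromatization needs halogenation–dehydrohalogenation or a quinone or iodine oxidant, and the resorcinol formed is itself easily halogenated. If aromatization is put off until after esterification, A6 is a vinylogous acid with two enol oxygens, its enol ester has anhydride character, and the oxidant would then meet the whole depside.
- **Comparison.** As with Alternative 1, the key step does nothing for ring A. The chosen strategy offers a direct answer to the C6 chain of ring A.

**Alternative 3:** Ring A is cut at C1–C2 and C5–C6.
- **Forward step.** Diene A7 (1,3-dimethoxy-1-(trimethylsilyloxy)buta-1,3-diene) adds to ynoate A8, the but-2-ynoic ester of the C4 oxygen of 12 that carries the chain ketone as a dioxolane. The CH2 terminus of the diene bonds to the β-carbon of the ynoate and the ketene acetal carbon to the α-carbon. Loss of one methoxyl group aromatizes the adduct to A9, the benzyl ester of 16 with the ketone still as its dioxolane.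
- **For it.** The depside ester is formed from an unhindered alkynoic acid, so the weakest bond-forming step of the chosen route (step 8) has no counterpart. Ring A appears with its C2 hydroxyl free, so no benzyl ether is needed there. The ketone is never a carbinol beside the aryl ester, so step 9 has no counterpart either. On these three points the alternative is stronger.
- **Against it.** The alkynoic acid with its ketal must be built in several steps. Aryl ynoates are strong Michael acceptors and acyl donors. A β-alkyl ynoate is a sluggish dienophile, and the heat it needs is what the ketene acetal diene does not tolerate. Regiochemistry rests on polarity alone. The dioxolane must finally be hydrolysed by acid next to the depside, the condition under which the keto ester closes to an isocoumarin.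
- **Comparison.** The chosen strategy buys ring A with its oxygen pattern certain, adds the chain in one catalytic C–H functionalization, and needs fewer steps before the halves meet. What it gives up is the easy esterification.

Key step: step 3

Remark on the chemistry: epoxide 4 is used as the racemate, so compounds 5 to 9, 13 and 14 are racemic at the carbinol carbon; that centre is destroyed in step 9 and the target is achiral.

## Route

Step 1
Reactants: 1 2-hydroxy-4-methoxybenzoic acid
Product: 2 benzyl 2-(benzyloxy)-4-methoxybenzoate
Conditions: BnBr (2.4 equiv), K2CO3 (3 equiv), DMF, 60 °C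
Reagents that add atoms: benzyl bromide, BrCc1ccccc1
Why: Williamson etherification of the phenoxide and SN2 alkylation of the carboxylate in one flask; warm DMF and an excess of bromide are used because the salicylic hydroxyl is hydrogen-bonded and reacts last.

Step 2
Reactants: 2 benzyl 2-(benzyloxy)-4-methoxybenzoate
Product: 3 2-(benzyloxy)-4-methoxybenzoic acid
Conditions: KOH (3 equiv), MeOH/THF/H2O, 65 °C; then 1 M HCl
Reagents that add atoms: potassium hydroxide, [K+].[OH-]
Why: Saponification by acyl–oxygen cleavage of an ester with only one ortho substituent; the aryl benzyl ether is inert to hydroxide, so the phenol stays protected.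

Step 3
Reactants: 3 2-(benzyloxy)-4-methoxybenzoic acid; 4 2-propyloxirane (racemic)
Product: 6 8-(benzyloxy)-6-methoxy-3-propyl-3,4-dihydroisochromen-1-one (racemic), via 2-(benzyloxy)-6-(2-hydroxypentyl)-4-methoxybenzoic acid 5 (not isolated)
Conditions: Pd(OAc)2 (10 mol%), N-acetyl-L-tert-leucine (20 mol%), KOAc (1.0 equiv), 4 (2.5 equiv), 1,1,1,3,3,3-hexafluoropropan-2-ol (HFIP), 75 °C, sealed tube
Reagents that add atoms: none
Why: This is the known palladium-catalysed, carboxylate-directed ortho C–H alkylation of benzoic acids with terminal epoxides, which gives 3,4-dihydroisocoumarins in one step. KOAc converts 3 into its potassium carboxylate, which binds divalent palladium through oxygen, and the N-acetyl amino acid ligand serves as the internal base in a concerted metalation–deprotonation at C6 that gives a five-membered palladacycle. The aryl–palladium bond then opens 4 at its unsubstituted CH2 in an SN2-like manner, which forms the C6–CH2 bond and leaves the carbinol carbon of 4 untouched. Protonation of the palladium alkoxide by AcOH or HFIP releases hydroxy acid 5 and divalent palladium with no change of oxidation state. In the warm, weakly acidic medium 5 closes the six-membered lactone by 6-exo-trig attack of the hydroxyl on the carboxyl carbon with loss of water. No stereocentre is created: the one at C3 of 6 comes unchanged from racemic 4, so 6 is racemic whatever the ligand. The step needs site selectivity on the arene and on the epoxide. C6 is the only C–H ortho to the carboxylate because C2 carries the benzyloxy group; it is meta to both ether oxygens and gains no resonance activation from them (C3 and C5 are the electron-richer sites), but it alone can reach a metal held by the carboxylate, and the epoxide is attacked at its terminus for steric reasons.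

Step 4
Reactants: 6 8-(benzyloxy)-6-methoxy-3-propyl-3,4-dihydroisochromen-1-one (racemic)
Product: 7 potassium 2-(benzyloxy)-6-(2-hydroxypentyl)-4-methoxybenzoate (racemic)
Conditions: KOH (1.05 equiv), THF/MeOH/H2O, 50 °C; evaporate, dry by azeotrope with toluene
Reagents that add atoms: potassium hydroxide, [K+].[OH-]
Why: Lactone saponification by acyl–oxygen cleavage; the product is kept as the dry carboxylate salt and never acidified, because the carboxylate is not electrophilic and cannot close back to 6.

Step 5
Reactants: 7 potassium 2-(benzyloxy)-6-(2-hydroxypentyl)-4-methoxybenzoate (racemic)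
Product: 9 2-(benzyloxy)-6-[2-(tert-butyldimethylsilyloxy)pentyl]-4-methoxybenzoic acid (racemic), via bis-silylated hydroxy acid 8 (not isolated)
Conditions: TBSCl (3 equiv), imidazole (6 equiv), DMF, rt; then K2CO3 (1 equiv), MeOH/THF/H2O, 0 °C to rt; cold aq. KHSO4 to pH 4–5
Reagents that add atoms: tert-butyldimethylsilyl chloride, CC(C)(C)[Si](C)(C)Cl
Why: Silylation turns the carboxylate into a silyl ester and the secondary carbinol into a silyl ether (8); carbonate in aqueous methanol then cleaves only the silyl ester, since nucleophiles attack the silicon of a silyl ester far faster than that of a hindered secondary silyl ether. The carboxyl stays a salt or silyl ester until the carbinol is capped, so the hydroxy acid cannot relactonize, and the final acidification is cold and mild to spare the silyl ether.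

Step 6
Reactants: 10 olivetol (5-pentylbenzene-1,3-diol)
Product: 11 olivetolic acid (2,4-dihydroxy-6-pentylbenzoic acid)
Conditions: MeOMgOCO2Me (2 M in DMF, 6 equiv), 120 °C, N2; then cold 2 M HCl
Reagents that add atoms: methoxymagnesium methyl carbonate, COC(=O)O[Mg]OC
Why: Kolbe–Schmitt-type carboxylation through the magnesium phenoxide: the reagent transfers its carbonate carbon to a ring carbon ortho to a phenoxide oxygen, and the product is held as a magnesium salicylate chelate that resists decarboxylation until the cold acidic work-up. C4 of 10 (ortho to one hydroxyl, para to the other) is the position electrophiles normally take in 5-alkylresorcinols, and the carboxylation is expected to follow that preference over C2.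

Step 7
Reactants: 11 olivetolic acid (2,4-dihydroxy-6-pentylbenzoic acid)
Product: 12 benzyl 2,4-dihydroxy-6-pentylbenzoate
Conditions: BnBr (1.05 equiv), KHCO3 (1.2 equiv), DMF, rt
Reagents that add atoms: benzyl bromide, BrCc1ccccc1
Why: Hydrogencarbonate deprotonates only the carboxylic acid, so SN2 alkylation occurs at the carboxylate and both phenols stay free; the mild, cool conditions avoid decarboxylation of 11.

Step 8
Reactants: 9 2-(benzyloxy)-6-[2-(tert-butyldimethylsilyloxy)pentyl]-4-methoxybenzoic acid (racemic); 12 benzyl 2,4-dihydroxy-6-pentylbenzoate
Product: 13 benzyl 4-({2-(benzyloxy)-6-[2-(tert-butyldimethylsilyloxy)pentyl]-4-methoxybenzoyl}oxy)-2-hydroxy-6-pentylbenzoate (racemic)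
Conditions: DCC (1.3 equiv), DMAP (0.3 equiv), CH2Cl2, 0 °C to rt
Reagents that add atoms: none
Why: Steglich esterification: DCC converts 9 into the O-acylisourea, DMAP relays the acyl group as an acylpyridinium ion, and the unhindered C4 hydroxyl of 12 attacks it, while the C2 hydroxyl is held in a hydrogen bond to the benzyl ester carbonyl and stays free. A carbodiimide is preferred to an anhydride-forming activator, which would ionize this electron-rich acid to an acylium ion that the δ-silyloxy oxygen would capture to return 6.

Step 9
Reactants: 13 benzyl 4-({2-(benzyloxy)-6-[2-(tert-butyldimethylsilyloxy)pentyl]-4-methoxybenzoyl}oxy)-2-hydroxy-6-pentylbenzoate (racemic)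
Product: 15 benzyl 4-{[2-(benzyloxy)-4-methoxy-6-(2-oxopentyl)benzoyl]oxy}-2-hydroxy-6-pentylbenzoate, via free carbinol depside 14 (not isolated)
Conditions: CrO3, H2SO4, H2O (Jones reagent, 3 equiv), acetone, 0 °C to rt; iPrOH quench
Reagents that add atoms: none
Why: Jones oxidation applied directly to the silyl ether: the aqueous H2SO4 of the reagent hydrolyses the Si–O bond slowly, and carbinol 14 is oxidized through its chromate ester by hexavalent chromium much faster than it is formed, so it should not build up and attack the neighbouring aryl ester. The benzyl ether, benzyl ester and hydrogen-bonded phenol should tolerate cold chromic acid for the time needed, and the racemic centre is erased.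

Step 10
Reactants: 15 benzyl 4-{[2-(benzyloxy)-4-methoxy-6-(2-oxopentyl)benzoyl]oxy}-2-hydroxy-6-pentylbenzoate
Product: 16 glomelliferic acid
Conditions: H2 (1 atm), 10% Pd/C, EtOAc, rt
Reagents that add atoms: none
Why: Hydrogenolysis cleaves the benzylic C–O bonds of the aryl benzyl ether and the benzyl ester under neutral conditions; the dialkyl ketone, the aryl ester and the arenes are not reduced at 1 atm and room temperature, and no acid or base is present to open the depside or decarboxylate ring B.

## Compound list

1 | 2-hydroxy-4-methoxybenzoic acid | COc1ccc(C(=O)O)c(O)c1 | starting material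
2 | benzyl 2-(benzyloxy)-4-methoxybenzoate | COc1ccc(C(=O)OCc2ccccc2)c(OCc2ccccc2)c1 | intermediate
3 | 2-(benzyloxy)-4-methoxybenzoic acid | COc1ccc(C(=O)O)c(OCc2ccccc2)c1 | intermediate
4 | 2-propyloxirane (racemic) | CCCC1CO1 | starting material
5 | 2-(benzyloxy)-6-(2-hydroxypentyl)-4-methoxybenzoic acid (racemic, not isolated) | CCCC(O)Cc1cc(OC)cc(OCc2ccccc2)c1C(=O)O | intermediate
6 | 8-(benzyloxy)-6-methoxy-3-propyl-3,4-dihydroisochromen-1-one (racemic) | CCCC1Cc2cc(OC)cc(OCc3ccccc3)c2C(=O)O1 | intermediate
7 | potassium 2-(benzyloxy)-6-(2-hydroxypentyl)-4-methoxybenzoate (racemic) | CCCC(O)Cc1cc(OC)cc(OCc2ccccc2)c1C(=O)[O-].[K+] | intermediate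
8 | tert-butyldimethylsilyl 2-(benzyloxy)-6-[2-(tert-butyldimethylsilyloxy)pentyl]-4-methoxybenzoate (racemic, not isolated) | CCCC(O[Si](C)(C)C(C)(C)C)Cc1cc(OC)cc(OCc2ccccc2)c1C(=O)O[Si](C)(C)C(C)(C)C | intermediate
9 | 2-(benzyloxy)-6-[2-(tert-butyldimethylsilyloxy)pentyl]-4-methoxybenzoic acid (racemic) | CCCC(O[Si](C)(C)C(C)(C)C)Cc1cc(OC)cc(OCc2ccccc2)c1C(=O)O | intermediate
10 | olivetol (5-pentylbenzene-1,3-diol) | CCCCCc1cc(O)cc(O)c1 | starting material
11 | olivetolic acid (2,4-dihydroxy-6-pentylbenzoic acid) | CCCCCc1cc(O)cc(O)c1C(=O)O | intermediate
12 | benzyl 2,4-dihydroxy-6-pentylbenzoate | CCCCCc1cc(O)cc(O)c1C(=O)OCc1ccccc1 | intermediate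
13 | benzyl 4-({2-(benzyloxy)-6-[2-(tert-butyldimethylsilyloxy)pentyl]-4-methoxybenzoyl}oxy)-2-hydroxy-6-pentylbenzoate (racemic) | CCCCCc1cc(OC(=O)c2c(OCc3ccccc3)cc(OC)cc2CC(CCC)O[Si](C)(C)C(C)(C)C)cc(O)c1C(=O)OCc1ccccc1 | intermediate
14 | benzyl 4-{[2-(benzyloxy)-6-(2-hydroxypentyl)-4-methoxybenzoyl]oxy}-2-hydroxy-6-pentylbenzoate (racemic, not isolated) | CCCCCc1cc(OC(=O)c2c(OCc3ccccc3)cc(OC)cc2CC(O)CCC)cc(O)c1C(=O)OCc1ccccc1 | intermediate
15 | benzyl 4-{[2-(benzyloxy)-4-methoxy-6-(2-oxopentyl)benzoyl]oxy}-2-hydroxy-6-pentylbenzoate | CCCCCc1cc(OC(=O)c2c(OCc3ccccc3)cc(OC)cc2CC(=O)CCC)cc(O)c1C(=O)OCc1ccccc1 | intermediate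
16 | glomelliferic acid (2-hydroxy-4-{[2-hydroxy-4-methoxy-6-(2-oxopentyl)benzoyl]oxy}-6-pentylbenzoic acid) | CCCCCc1cc(OC(=O)c2c(O)cc(OC)cc2CC(=O)CCC)cc(O)c1C(=O)O | target

## Step count and least certain steps

Total step count: 10. Longest linear sequence: 8 steps (steps 1, 2, 3, 4, 5, 8, 9, 10, from 1 to 16); the ring B branch (steps 6 and 7) joins at step 8.

**Step 3 (key step).**
- Risk: palladation at C6 may be slow, because C6 is meta to both ether oxygens. Undirected palladation at the richer C3 and C5 positions, or opening and rearrangement of the epoxide by the hot ionizing solvent, could then consume material before the C–C bond forms.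
- Fallback: the lactone is built by classical organometallic chemistry, setting out from epoxide 4 and returning at 6. Commercial 3,5-dimethoxyphenylmagnesium chloride opens 4 at its CH2 under CuI catalysis to give 1-(3,5-dimethoxyphenyl)pentan-2-ol F1. NBS brominates the ring carbon next to the chain, para to one methoxyl, to give 1-(2-bromo-3,5-dimethoxyphenyl)pentan-2-ol F2. Two equivalents of n-BuLi (alkoxide formation, then bromine–lithium exchange), carboxylation with CO2 and acidification close 6,8-dimethoxy-3-propyl-3,4-dihydroisochromen-1-one F3. BCl3 removes selectively the methyl group next to the lactone carbonyl through a boron chelate to give 8-hydroxy-6-methoxy-3-propyl-3,4-dihydroisochromen-1-one F4. Benzylation with BnBr and K2CO3 gives 6.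

**Step 9.**
- Risk: if desilylation outruns oxidation, carbinol 14 transesterifies onto the depside carbonyl, closing lactone 6 and expelling ring B. Long exposure to hexavalent chromium may also oxidize the benzyl ether.
- Fallback: the ketone is installed and masked before the depside bond, so that no carbinol is ever set free beside the aryl ester; the route leaves at salt 7 and returns at 15. Allyl bromide in DMF alkylates 7 to allyl 2-(benzyloxy)-6-(2-hydroxypentyl)-4-methoxybenzoate F5. This is oxidized at once with Dess–Martin periodinane to allyl 2-(benzyloxy)-4-methoxy-6-(2-oxopentyl)benzoate F6. 1,2-Bis(trimethylsilyloxy)ethane with catalytic TMSOTf at low temperature gives allyl 2-(benzyloxy)-4-methoxy-6-[(2-propyl-1,3-dioxolan-2-yl)methyl]benzoate F7. Pd(PPh3)4 (zerovalent palladium) and morpholine remove the allyl group to give 2-(benzyloxy)-4-methoxy-6-[(2-propyl-1,3-dioxolan-2-yl)methyl]benzoic acid F8. DCC/DMAP coupling with 12 gives benzyl 4-({2-(benzyloxy)-4-methoxy-6-[(2-propyl-1,3-dioxolan-2-yl)methyl]benzoyl}oxy)-2-hydroxy-6-pentylbenzoate F9. Pyridinium p-toluenesulfonate in wet acetone unmasks the ketone and gives 15.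

**Step 8.**
- Risk: the phenol may attack the shielded carbonyl slowly, so that the O-acylisourea rearranges to the N-acylurea. The activated carboxyl may also be captured by the silyloxy oxygen, returning lactone 6.
- Fallback: the acid is converted into an isolated acyl halide, setting out from 9 and returning at 13. 1-Chloro-N,N,2-trimethylprop-1-en-1-amine in CH2Cl2 converts 9 under neutral conditions into 2-(benzyloxy)-6-[2-(tert-butyldimethylsilyloxy)pentyl]-4-methoxybenzoyl chloride F10. This small, compact acyl donor is then added to 12 with Et3N and DMAP at 0 °C. No carbodiimide is present, so the urea rearrangement cannot occur.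

**Step 5.**
- Risk: relactonization to 6 at the silyl ester stage or during acidification, and partial loss of the silyl ether on work-up.
- Fallback: the carboxyl is held as an alkyl ester while the carbinol is capped, setting out from 7 and returning at 9. MeI in DMF gives methyl 2-(benzyloxy)-6-(2-hydroxypentyl)-4-methoxybenzoate F11. TBSOTf and 2,6-lutidine at −78 °C silylate the carbinol faster than it can lactonize and give methyl 2-(benzyloxy)-6-[2-(tert-butyldimethylsilyloxy)pentyl]-4-methoxybenzoate F12. The hindered ester is then cleaved at its methyl carbon by SN2 attack of lithium propane-1-thiolate in a dipolar aprotic solvent, which needs no access to the shielded carbonyl, and mild acidification gives 9.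

**Step 6.**
- Risk: carboxylation at C2, between the two hydroxyls, instead of at C4, and decarboxylation of 11 during the acidic work-up.
- Fallback: the carboxyl carbon is introduced as an aldehyde, setting out from 10 and returning at 11. Vilsmeier–Haack formylation (POCl3, DMF, then aqueous hydrolysis) gives 2,4-dihydroxy-6-pentylbenzaldehyde F13. Benzylation of both phenols (BnBr, K2CO3) gives 2,4-bis(benzyloxy)-6-pentylbenzaldehyde F14. Pinnick oxidation (NaClO2, NaH2PO4, 2-methylbut-2-ene) gives 2,4-bis(benzyloxy)-6-pentylbenzoic acid F15. Hydrogenolysis over Pd/C gives 11.

## Further compounds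

F1 | step 3 | 1-(3,5-dimethoxyphenyl)pentan-2-ol (racemic) | CCCC(O)Cc1cc(OC)cc(OC)c1
F2 | step 3 | 1-(2-bromo-3,5-dimethoxyphenyl)pentan-2-ol (racemic) | CCCC(O)Cc1cc(OC)cc(OC)c1Br
F3 | step 3 | 6,8-dimethoxy-3-propyl-3,4-dihydroisochromen-1-one (racemic) | CCCC1Cc2cc(OC)cc(OC)c2C(=O)O1
F4 | step 3 | 8-hydroxy-6-methoxy-3-propyl-3,4-dihydroisochromen-1-one (racemic) | CCCC1Cc2cc(OC)cc(O)c2C(=O)O1
F5 | step 9 | allyl 2-(benzyloxy)-6-(2-hydroxypentyl)-4-methoxybenzoate (racemic) | CCCC(O)Cc1cc(OC)cc(OCc2ccccc2)c1C(=O)OCC=C
F6 | step 9 | allyl 2-(benzyloxy)-4-methoxy-6-(2-oxopentyl)benzoate | CCCC(=O)Cc1cc(OC)cc(OCc2ccccc2)c1C(=O)OCC=C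
F7 | step 9 | allyl 2-(benzyloxy)-4-methoxy-6-[(2-propyl-1,3-dioxolan-2-yl)methyl]benzoate | CCCC1(Cc2cc(OC)cc(OCc3ccccc3)c2C(=O)OCC=C)OCCO1
F8 | step 9 | 2-(benzyloxy)-4-methoxy-6-[(2-propyl-1,3-dioxolan-2-yl)methyl]benzoic acid | CCCC1(Cc2cc(OC)cc(OCc3ccccc3)c2C(=O)O)OCCO1
F9 | step 9 | benzyl 4-({2-(benzyloxy)-4-methoxy-6-[(2-propyl-1,3-dioxolan-2-yl)methyl]benzoyl}oxy)-2-hydroxy-6-pentylbenzoate | CCCCCc1cc(OC(=O)c2c(OCc3ccccc3)cc(OC)cc2CC2(CCC)OCCO2)cc(O)c1C(=O)OCc1ccccc1
F10 | step 8 | 2-(benzyloxy)-6-[2-(tert-butyldimethylsilyloxy)pentyl]-4-methoxybenzoyl chloride (racemic) | CCCC(O[Si](C)(C)C(C)(C)C)Cc1cc(OC)cc(OCc2ccccc2)c1C(=O)Cl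
F11 | step 5 | methyl 2-(benzyloxy)-6-(2-hydroxypentyl)-4-methoxybenzoate (racemic) | CCCC(O)Cc1cc(OC)cc(OCc2ccccc2)c1C(=O)OC
F12 | step 5 | methyl 2-(benzyloxy)-6-[2-(tert-butyldimethylsilyloxy)pentyl]-4-methoxybenzoate (racemic) | CCCC(O[Si](C)(C)C(C)(C)C)Cc1cc(OC)cc(OCc2ccccc2)c1C(=O)OC
F13 | step 6 | 2,4-dihydroxy-6-pentylbenzaldehyde | CCCCCc1cc(O)cc(O)c1C=O
F14 | step 6 | 2,4-bis(benzyloxy)-6-pentylbenzaldehyde | CCCCCc1cc(OCc2ccccc2)cc(OCc2ccccc2)c1C=O
F15 | step 6 | 2,4-bis(benzyloxy)-6-pentylbenzoic acid | CCCCCc1cc(OCc2ccccc2)cc(OCc2ccccc2)c1C(=O)O
A1 | alternative 1 | 1-fluoro-3,5-dimethoxybenzene | COc1cc(F)cc(OC)c1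
A2 | alternative 1 | 3,5-dimethoxybenzyne | COC1=CC(OC)=CC#C1
A3 | alternative 1 | 2,4-dimethoxy-6-pentylbenzoic acid | CCCCCc1cc(OC)cc(OC)c1C(=O)O
A4 | alternative 2 | (E)-non-3-en-2-one | CCCCC/C=C/C(C)=O
A5 | alternative 2 | dibenzyl malonate | O=C(CC(=O)OCc1ccccc1)OCc1ccccc1
A6 | alternative 2 | benzyl 2-hydroxy-4-oxo-6-pentylcyclohex-2-ene-1-carboxylate (racemic) | CCCCCC1CC(=O)C=C(O)C1C(=O)OCc1ccccc1
A7 | alternative 3 | 1,3-dimethoxy-1-(trimethylsilyloxy)buta-1,3-diene | C=C(OC)C=C(OC)O[Si](C)(C)C
A8 | alternative 3 | benzyl 2-hydroxy-6-pentyl-4-{[4-(2-propyl-1,3-dioxolan-2-yl)but-2-ynoyl]oxy}benzoate | CCCCCc1cc(OC(=O)C#CCC2(CCC)OCCO2)cc(O)c1C(=O)OCc1ccccc1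
A9 | alternative 3 | benzyl 2-hydroxy-4-({2-hydroxy-4-methoxy-6-[(2-propyl-1,3-dioxolan-2-yl)methyl]benzoyl}oxy)-6-pentylbenzoate | CCCCCc1cc(OC(=O)c2c(O)cc(OC)cc2CC2(CCC)OCCO2)cc(O)c1C(=O)OCc1ccccc1
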